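The 3,6-dihydro-2H-pyran ring is disconnected across O1–C6 and C2–C3. Its C4=C5 alkene with the chain on C5 is a transposed enone, so O1–C2 map onto the carbonyl of a silyl-capped ynal and C3–C6 onto a 1-methoxy-3-silyloxybutadiene that already carries the homofarnesyl chain on its C2. One catalytic asymmetric hetero-Diels–Alder reaction closes the ring, forms both ring bonds and sets C2, the only stereocentre, as (S). The precursor is an E enol ether/silyl enol ether diene whose oxygen pattern forces the chain onto C5. Afterwards the C4 oxygen is removed with allylic transposition and the alkyne becomes the acrylic acid.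

Key step: step 6

Remarks on the chemistry
- Numbering: the pyran atoms are O1, C2 (stereocentre), C3, C4, C5 (chain-bearing) and C6 throughout.
- Structure check: C2 is (S) in the cycloadduct and in the target, because its carbon substituent (alkynyl, later 1-carboxyvinyl) outranks C3 at every stage, so the descriptor does not change along the route.
- Precursor design: base-mediated formylation of a methyl n-alkyl ketone is not reliably selective for the methylene carbon once the alkyl group is longer than ethyl, and attack at the methyl group would put the chain on the wrong diene carbon. The β-methoxy enone 7 is therefore built by a cross-coupling that fixes the chain on the α-carbon by construction.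
- Silyl group: a triethylsilyl enol ether is used because a diene of this mass cannot be distilled and has to survive filtration through deactivated silica.
- Assumption: (salen)CrBF4 denotes the tetrafluoroborate of trivalent chromium bound to the dianion of N,N'-bis(3,5-di-tert-butylsalicylidene)-trans-1,2-cyclohexanediamine. Its (S,S) antipode is taken to give (S)-C2 by analogy with simple aldehydes; if the first run shows the opposite sense, the (R,R) antipode is used and nothing else changes.

Step 1
Reactants: 1 (2E,6E)-farnesol
Product: 2 (2E,6E)-farnesal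
Conditions: MnO2 (activated, excess), CH2Cl2, rt
Reagents that add atoms: none
Why: Activated MnO2 is a chemoselective oxidant for allylic alcohols (allylic oxidation) that stops at the enal and should leave the 2E geometry and the other alkenes untouched.

Step 2
Reactants: 2 (2E,6E)-farnesal
Product: 3 (3E,7E)-4,8,12-trimethyltrideca-1,3,7,11-tetraene
Conditions: Ph3PCH3Br, KOtBu, THF, 0 °C to rt
Reagents that add atoms: methyltriphenylphosphonium bromide, C[P+](c1ccccc1)(c1ccccc1)c1ccccc1.[Br-]
Why: Wittig methylenation of the enal with the non-stabilised ylide should give the terminal 1,3-diene without touching the existing trisubstituted alkenes, and no stereocentre is formed.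

Step 3
Reactants: 4 (E)-4-methoxybut-3-en-2-one
Product: 5 (Z)-3-iodo-4-methoxybut-3-en-2-one
Conditions: NIS, AcOH, CH2Cl2, rt, dark; then Et3N, 0 °C
Reagents that add atoms: N-iodosuccinimide, O=C1CCC(=O)N1I
Why: C3 is the nucleophilic carbon of this push–pull alkene, so iodonium adds there and base-induced loss of acetic acid from the iodo-acetoxy adduct (electrophilic α-iodination of a vinylogous ester by addition–elimination) should give the α-iodo enone with the methoxy group anti to the acetyl group.

Step 4
Reactants: 3 (3E,7E)-4,8,12-trimethyltrideca-1,3,7,11-tetraene; 5 (Z)-3-iodo-4-methoxybut-3-en-2-one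
Product: 7 (3E,6E,10E)-3-(methoxymethylidene)-7,11,15-trimethylhexadeca-6,10,14-trien-2-one, via homofarnesyl-9-BBN 6 (not isolated)
Conditions: 9-BBN, THF, 0 °C to rt; then 5, PdCl2(dppf) (5 mol %), AsPh3, Cs2CO3, DMF/H2O, rt
Reagents that add atoms: none
Why: 9-BBN hydroborates only the monosubstituted terminal alkene of the diene with boron on C1, and the resulting primary alkylborane should undergo B-alkyl Suzuki–Miyaura coupling with the α-iodo enone with retention of the enol ether geometry, so that the chain sits on C3 of the enone by construction and not by a regioselective enolisation.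

Step 5
Reactants: 7 (3E,6E,10E)-3-(methoxymethylidene)-7,11,15-trimethylhexadeca-6,10,14-trien-2-one
Product: 8 (E)-1-methoxy-2-[(3E,7E)-4,8,12-trimethyltrideca-3,7,11-trienyl]-3-(triethylsilyloxy)buta-1,3-diene
Conditions: TESOTf, Et3N, Et2O, –78 to 0 °C; filtration through Et3N-deactivated silica
Reagents that add atoms: triethylsilyl trifluoromethanesulfonate, CC[Si](CC)(CC)OS(=O)(=O)C(F)(F)F
Why: Soft enolisation (O-silylation of the vinylogous ester, then amine deprotonation of the acetyl methyl group, the only position whose deprotonation neutralises the silyloxy-allyl cation) should give the cross-conjugated silyl enol ether with the E enol ether unchanged.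

Step 6
Reactants: 8 (E)-1-methoxy-2-[(3E,7E)-4,8,12-trimethyltrideca-3,7,11-trienyl]-3-(triethylsilyloxy)buta-1,3-diene; 9 3-(trimethylsilyl)propynal
Product: 11 (S)-5-[(3E,7E)-4,8,12-trimethyltrideca-3,7,11-trienyl]-2-[(trimethylsilyl)ethynyl]-2,3-dihydro-4H-pyran-4-one, via 2-methoxy-4-silyloxy dihydropyran cycloadduct 10 (not isolated)
Conditions: (S,S)-(salen)CrBF4 (5 mol %, trivalent chromium), 4 Å MS, TBME, –30 to 0 °C; then TFA (cat.), CH2Cl2, 0 °C, short contact
Reagents that add atoms: none
Why: The cationic trivalent chromium centre binds the ynal carbonyl, and the diene adds in a concerted but asynchronous [4+2] in which the silyl enol ether terminus bonds to the carbonyl carbon (C2–C3) ahead of the carbonyl oxygen bonding to the methoxy-bearing carbon (O1–C6); the closest known reaction is the chromium salen catalysed hetero-Diels–Alder reaction of aldehydes with 1-alkoxy-3-silyloxy dienes. The pyran ring is closed by the cycloaddition itself, both ring bonds coming from the union of the four-carbon diene with the two-atom C=O unit, and TFA then expels methanol and the silyl group from 10 to unmask the enone. The only new stereocentre, C2, is set under catalyst control, the salen ligand leaving one face of the bound aldehyde open to the diene. The step needs regioselectivity, which the push–pull oxygen pattern of the diene secures because its unsubstituted silyl enol ether terminus is the only strongly nucleophilic carbon. It also needs chemoselectivity for the C=O over the C≡C of the ynal and over the chain alkenes, which is secured by Lewis acid activation of the carbonyl, by the silyl cap on the alkyne and by the low nucleophilicity of isolated trisubstituted alkenes.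

Step 7
Reactants: 11 (S)-5-[(3E,7E)-4,8,12-trimethyltrideca-3,7,11-trienyl]-2-[(trimethylsilyl)ethynyl]-2,3-dihydro-4H-pyran-4-one
Product: 12 (2S,4S)-5-[(3E,7E)-4,8,12-trimethyltrideca-3,7,11-trienyl]-2-[(trimethylsilyl)ethynyl]-3,4-dihydro-2H-pyran-4-ol
Conditions: NaBH4, CeCl3·7H2O, MeOH, –40 °C
Reagents that add atoms: none
Why: Luche reduction delivers hydride 1,2 to the carbonyl of the vinylogous ester, substrate control from the C2 substituent should favour the 2,4-cis (4S) alcohol, and the configuration at C4 is of no consequence because C4 becomes sp2 again in step 8.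

Step 8
Reactants: 12 (2S,4S)-5-[(3E,7E)-4,8,12-trimethyltrideca-3,7,11-trienyl]-2-[(trimethylsilyl)ethynyl]-3,4-dihydro-2H-pyran-4-ol
Product: 13 (S)-5-[(3E,7E)-4,8,12-trimethyltrideca-3,7,11-trienyl]-2-[(trimethylsilyl)ethynyl]-3,6-dihydro-2H-pyran
Conditions: Et3SiH (5 equiv), BF3·OEt2 (1.2 equiv), CH2Cl2, –78 to –40 °C
Reagents that add atoms: none
Why: In this Ferrier-type reductive rearrangement BF3 ionises the C4 hydroxyl to the O1-stabilised allyl cation spanning C4–C5–C6, Et3SiH delivers hydride to C6 (the oxocarbenium carbon) to leave the C4=C5 alkene, C2 is not involved, and the low temperature and excess silane should outrun attack by the chain alkenes, the nearest of which could only close a strained five-membered ring.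

Step 9
Reactants: 13 (S)-5-[(3E,7E)-4,8,12-trimethyltrideca-3,7,11-trienyl]-2-[(trimethylsilyl)ethynyl]-3,6-dihydro-2H-pyran
Product: 14 (S)-2-ethynyl-5-[(3E,7E)-4,8,12-trimethyltrideca-3,7,11-trienyl]-3,6-dihydro-2H-pyran
Conditions: K2CO3 (cat.), MeOH, rt
Reagents that add atoms: none
Why: Methanolysis of the C(sp)–Si bond by catalytic methoxide is a standard alkyne desilylation that should not affect the ring, the polyene or C2.

Step 10
Reactants: 14 (S)-2-ethynyl-5-[(3E,7E)-4,8,12-trimethyltrideca-3,7,11-trienyl]-3,6-dihydro-2H-pyran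
Product: 15 methyl 2-[(2S)-5-[(3E,7E)-4,8,12-trimethyltrideca-3,7,11-trienyl]-3,6-dihydro-2H-pyran-2-yl]prop-2-enoate
Conditions: Pd(OAc)2 (5 mol %), 2-PyPPh2, MsOH (cat.), CO (1 atm), MeOH, 45 °C
Reagents that add atoms: carbon monoxide, [C-]#[O+]; methanol, CO
Why: Palladium-catalysed hydromethoxycarbonylation of a terminal alkyne with the 2-pyridylphosphine ligand is Markovnikov-selective, placing the CO2Me group on the internal alkyne carbon to give the 2-substituted acrylate, and neither C2 nor the trisubstituted alkenes take part because the acid co-catalyst is buffered by the excess ligand.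

Step 11
Reactants: 15 methyl 2-[(2S)-5-[(3E,7E)-4,8,12-trimethyltrideca-3,7,11-trienyl]-3,6-dihydro-2H-pyran-2-yl]prop-2-enoate
Product: 16 2-[(2S)-5-[(3E,7E)-4,8,12-trimethyltrideca-3,7,11-trienyl]-3,6-dihydro-2H-pyran-2-yl]prop-2-enoic acid
Conditions: LiOH·H2O, THF/MeOH/H2O, 0 °C to rt; then 1 M HCl to pH 3, 0 °C
Reagents that add atoms: lithium hydroxide, [Li+].[OH-]
Why: Saponification of the methyl ester with LiOH under mild conditions should give the acid without conjugate addition to the acrylate or epimerisation at C2, whose hydrogen is not acidic enough for hydroxide.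

Compound list
1 | (2E,6E)-farnesol, (2E,6E)-3,7,11-trimethyldodeca-2,6,10-trien-1-ol | OC/C=C(\C)CC/C=C(\C)CCC=C(C)C | starting material
2 | (2E,6E)-farnesal, (2E,6E)-3,7,11-trimethyldodeca-2,6,10-trienal | O=C/C=C(\C)CC/C=C(\C)CCC=C(C)C | intermediate
3 | (3E,7E)-4,8,12-trimethyltrideca-1,3,7,11-tetraene | C=C/C=C(\C)CC/C=C(\C)CCC=C(C)C | intermediate
4 | (E)-4-methoxybut-3-en-2-one | CO/C=C/C(C)=O | starting material
5 | (Z)-3-iodo-4-methoxybut-3-en-2-one (iodine cis to methoxy, acetyl trans to methoxy) | CO/C=C(\I)C(C)=O | intermediate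
6 | 9-[(3E,7E)-4,8,12-trimethyltrideca-3,7,11-trienyl]-9-borabicyclo[3.3.1]nonane (homofarnesyl-9-BBN, formed in the flask) | CC(C)=CCC/C(C)=C/CC/C(C)=C/CCB1C2CCCC1CCC2 | intermediate
7 | (3E,6E,10E)-3-(methoxymethylidene)-7,11,15-trimethylhexadeca-6,10,14-trien-2-one (methoxy trans to acetyl) | CO/C=C(/C(C)=O)CC/C=C(\C)CC/C=C(\C)CCC=C(C)C | intermediate
8 | (E)-1-methoxy-2-[(3E,7E)-4,8,12-trimethyltrideca-3,7,11-trienyl]-3-(triethylsilyloxy)buta-1,3-diene | CO/C=C(/C(=C)O[Si](CC)(CC)CC)CC/C=C(\C)CC/C=C(\C)CCC=C(C)C | intermediate
9 | 3-(trimethylsilyl)propynal | C[Si](C)(C)C#CC=O | starting material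
10 | (6S)-2-methoxy-4-(triethylsilyloxy)-3-[(3E,7E)-4,8,12-trimethyltrideca-3,7,11-trienyl]-6-[(trimethylsilyl)ethynyl]-5,6-dihydro-2H-pyran (acetal carbon left unspecified since it is lost; formed in the flask) | COC1O[C@H](C#C[Si](C)(C)C)CC(O[Si](CC)(CC)CC)=C1CC/C=C(\C)CC/C=C(\C)CCC=C(C)C | intermediate
11 | (S)-5-[(3E,7E)-4,8,12-trimethyltrideca-3,7,11-trienyl]-2-[(trimethylsilyl)ethynyl]-2,3-dihydro-4H-pyran-4-one | C[Si](C)(C)C#C[C@@H]1CC(=O)C(CC/C=C(\C)CC/C=C(\C)CCC=C(C)C)=CO1 | intermediate
12 | (2S,4S)-5-[(3E,7E)-4,8,12-trimethyltrideca-3,7,11-trienyl]-2-[(trimethylsilyl)ethynyl]-3,4-dihydro-2H-pyran-4-ol (2,4-cis) | C[Si](C)(C)C#C[C@@H]1C[C@H](O)C(CC/C=C(\C)CC/C=C(\C)CCC=C(C)C)=CO1 | intermediate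
13 | (S)-5-[(3E,7E)-4,8,12-trimethyltrideca-3,7,11-trienyl]-2-[(trimethylsilyl)ethynyl]-3,6-dihydro-2H-pyran | C[Si](C)(C)C#C[C@@H]1CC=C(CC/C=C(\C)CC/C=C(\C)CCC=C(C)C)CO1 | intermediate
14 | (S)-2-ethynyl-5-[(3E,7E)-4,8,12-trimethyltrideca-3,7,11-trienyl]-3,6-dihydro-2H-pyran | C#C[C@@H]1CC=C(CC/C=C(\C)CC/C=C(\C)CCC=C(C)C)CO1 | intermediate
15 | methyl 2-[(2S)-5-[(3E,7E)-4,8,12-trimethyltrideca-3,7,11-trienyl]-3,6-dihydro-2H-pyran-2-yl]prop-2-enoate | C=C(C(=O)OC)[C@@H]1CC=C(CC/C=C(\C)CC/C=C(\C)CCC=C(C)C)CO1 | intermediate
16 | 2-[(2S)-5-[(3E,7E)-4,8,12-trimethyltrideca-3,7,11-trienyl]-3,6-dihydro-2H-pyran-2-yl]prop-2-enoic acid (CNP0171598.1) | C=C(C(=O)O)[C@@H]1CC=C(CC/C=C(\C)CC/C=C(\C)CCC=C(C)C)CO1 | target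

Total step count: 11 steps.
Longest linear sequence: 10 steps (steps 1, 2, 4, 5, 6, 7, 8, 9, 10, 11); step 3 is a one-step side branch.

Steps most likely to fail

1. Step 6 (key cycloaddition). The 2-alkyl diene may react sluggishly at the chromium centre, facial discrimination of the slim ynal may be poor, or the diene may be consumed by silyl transfer before it cycloadds. The fallback makes the same two ring bonds in two stages, setting out again from diene 8 and aldehyde 9. A Ti(OiPr)4/BINOL-catalysed (tetravalent titanium) Mukaiyama aldol addition of the silyl enol ether terminus to 9, with 4 Å MS in Et2O at –20 °C and the BINOL antipode chosen to give the (S)-carbinol, should give the open-chain β-hydroxy enone (1E,5S)-5-hydroxy-1-methoxy-2-[(3E,7E)-4,8,12-trimethyltrideca-3,7,11-trienyl]-7-(trimethylsilyl)hept-1-en-6-yn-3-one F1. Catalytic TFA in CH2Cl2 at 0 °C then adds the hydroxyl to the methoxy-bearing carbon and expels methanol, which returns the route to pyranone 11.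

2. Step 4 (hydroboration and B-alkyl coupling). Oxidative addition into the electron-rich iodide may be slow, β-hydride elimination may return the diene, the aqueous base may hydrolyse the enol ether, or the borane may also touch the internal alkene of the diene. The fallback needs no cross-coupling and sets out from farnesol 1.
 - PBr3 in Et2O at –10 °C gives (2E,6E)-farnesyl bromide F2.
 - Li2CuCl4-catalysed (divalent copper) coupling in THF at 0 °C with [2-(2-methyl-1,3-dioxolan-2-yl)ethyl]magnesium bromide F3, prepared from 2-(2-bromoethyl)-2-methyl-1,3-dioxolane and Mg, gives 2-methyl-2-[(4E,8E)-5,9,13-trimethyltetradeca-4,8,12-trienyl]-1,3-dioxolane F4.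
 - PPTS in wet acetone releases (6E,10E)-7,11,15-trimethylhexadeca-6,10,14-trien-2-one F5.
 - Claisen formylation with NaH and HCO2Me in THF gives (3Z,6E,10E)-3-(hydroxymethylidene)-7,11,15-trimethylhexadeca-6,10,14-trien-2-one F6.
 - O-methylation with Me2SO4 and K2CO3 in acetone returns the route to enone 7.
 
 The formylation is expected to attack the methyl group as well, so the isomeric enol ethers have to be separated by chromatography at the stage of 7. That is why this sequence is held in reserve.

3. Step 8 (reductive transposition). The allyl cation may be intercepted by a chain alkene before hydride arrives, the Lewis acid may trigger cyclisation or migration within the polyene, or hydride may be delivered to C4 as well as C6. The fallback avoids any cation and sets out from pyranone 11, bypassing 12. Conjugate reduction with LiBH(s-Bu)3 in THF at –78 °C and trapping of the resulting C4 enolate with PhNTf2 should give (S)-5-[(3E,7E)-4,8,12-trimethyltrideca-3,7,11-trienyl]-2-[(trimethylsilyl)ethynyl]-3,6-dihydro-2H-pyran-4-yl trifluoromethanesulfonate F7, in which C6 is already CH2 and the alkene already C4=C5. Reduction of the enol triflate with Pd(OAc)2 (divalent palladium precatalyst), PPh3, Bu3N and HCO2H in DMF, at the lowest temperature that turns over so that the silyl-capped alkyne is left alone, replaces the triflate by hydrogen and returns the route to 13.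

Further compounds
F1 | step 6 | (1E,5S)-5-hydroxy-1-methoxy-2-[(3E,7E)-4,8,12-trimethyltrideca-3,7,11-trienyl]-7-(trimethylsilyl)hept-1-en-6-yn-3-one | CO/C=C(/C(=O)C[C@H](O)C#C[Si](C)(C)C)CC/C=C(\C)CC/C=C(\C)CCC=C(C)C
F2 | step 4 | (2E,6E)-farnesyl bromide | BrC/C=C(\C)CC/C=C(\C)CCC=C(C)C
F3 | step 4 | [2-(2-methyl-1,3-dioxolan-2-yl)ethyl]magnesium bromide | CC1(CC[Mg]Br)OCCO1
F4 | step 4 | 2-methyl-2-[(4E,8E)-5,9,13-trimethyltetradeca-4,8,12-trienyl]-1,3-dioxolane | CC1(CCC/C=C(\C)CC/C=C(\C)CCC=C(C)C)OCCO1
F5 | step 4 | (6E,10E)-7,11,15-trimethylhexadeca-6,10,14-trien-2-one | CC(=O)CCC/C=C(\C)CC/C=C(\C)CCC=C(C)C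
F6 | step 4 | (3Z,6E,10E)-3-(hydroxymethylidene)-7,11,15-trimethylhexadeca-6,10,14-trien-2-one (enol form of the β-keto aldehyde) | O/C=C(\C(C)=O)CC/C=C(\C)CC/C=C(\C)CCC=C(C)C
F7 | step 8 | (S)-5-[(3E,7E)-4,8,12-trimethyltrideca-3,7,11-trienyl]-2-[(trimethylsilyl)ethynyl]-3,6-dihydro-2H-pyran-4-yl trifluoromethanesulfonate | C[Si](C)(C)C#C[C@@H]1CC(OS(=O)(=O)C(F)(F)F)=C(CC/C=C(\C)CC/C=C(\C)CCC=C(C)C)CO1
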